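**Retrosynthetic overview**
- Feature: the only ring, the tetrahydrofuran O1–C7(aryl)–C8(C9H2O-acyl)–C8'(C7'H2-aryl)–C9'H2, is a γ-aryl butenolide once C9' is a carbonyl and C8=C8' a double bond; C8 is then the β-carbon and C8' the α-carbon.
- End game: desilylation ⇐ esterification of the C9 alcohol ⇐ Tamao oxidation of a C9–Si bond; C8' ⇐ hydrogenation of C8'=C7'; ring CH2 (C9') ⇐ lactone C=O (DIBAL, then Et3SiH/BF3).
- Key disconnection: C8–C9 and C8'=C7' are cut together, back to butenolide 6, silylmethyl Grignard reagent 8 (as its cuprate) and aldehyde 2 (conjugate addition, aldol, elimination in one flask).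
- Butenolide 6 ⇐ Lindlar reduction and lactonisation of the ynoate from catalytic asymmetric addition of methyl propiolate to O-TIPS vanillin 2, which fixes C7.
- Ring order: the ring is closed once, as the lactone C7–O–C9' in step 3, and is kept to the end; no other ring is formed.

Key step: step 5

Assumption: the (R,R)-ProPhenol ligand is taken to give the (S)-carbinol 4 in step 2; if the sense of induction is the reverse, the (S,S)-ligand is used and nothing else changes.

**Step 1**
Reactants: 1 vanillin
Product: 2 3-methoxy-4-(triisopropylsilyloxy)benzaldehyde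
Conditions: TIPSCl, imidazole, DMF, 0 °C → rt
Reagents that add atoms: chlorotriisopropylsilane, CC(C)[Si](Cl)(C(C)C)C(C)C
Why: Silyl ether formation on the phenol is routine, and the bulky TIPS ether should tolerate the organometallic, hydride, cold Lewis-acid and hydrogenation steps that follow.

**Step 2**
Reactants: 2 3-methoxy-4-(triisopropylsilyloxy)benzaldehyde; 3 methyl propiolate
Product: 4 methyl (S)-4-hydroxy-4-[3-methoxy-4-(triisopropylsilyloxy)phenyl]but-2-ynoate
Conditions: Me2Zn, (R,R)-ProPhenol (cat.), Ph3PO (cat.), toluene, 4 °C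
Reagents that add atoms: none
Why: Zn–ProPhenol-catalysed asymmetric alkynylation of an aromatic aldehyde, in which the dinuclear zinc complex holds the aldehyde and the alkynylzinc and its chiral pocket selects the aldehyde face, sets C7 as the (S)-carbinol (the same spatial arrangement as 7R in the lactone and in the target, the descriptor changing only through CIP priorities).

**Step 3**
Reactants: 4 methyl (S)-4-hydroxy-4-[3-methoxy-4-(triisopropylsilyloxy)phenyl]but-2-ynoate
Product: 6 (R)-5-[3-methoxy-4-(triisopropylsilyloxy)phenyl]furan-2(5H)-one, via Z-hydroxy enoate 5 (not isolated)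
Conditions: H2 (1 atm), Lindlar catalyst, quinoline, EtOAc, rt; filter; PPTS (cat.), CH2Cl2, rt
Reagents that add atoms: none
Why: Lindlar cis-semihydrogenation places the hydroxyl and the ester on the same side of the alkene, so that lactonisation (intramolecular transesterification, 5-exo-trig) follows under mild acid; no bond to C7 is broken and its configuration is kept.

**Step 4**
Reactants: 7 (chloromethyl)(isopropoxy)dimethylsilane
Product: 8 [(isopropoxydimethylsilyl)methyl]magnesium chloride
Conditions: Mg turnings, BrCH2CH2Br (cat.), THF, reflux → rt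
Reagents that add atoms: magnesium, [Mg]
Why: Grignard formation from the α-silyl alkyl chloride is the standard way to this hydroxymethyl-anion equivalent, the hindered Si–O-isopropyl group being inert to the reagent.

**Step 5**
Reactants: 6 (R)-5-[3-methoxy-4-(triisopropylsilyloxy)phenyl]furan-2(5H)-one; 8 [(isopropoxydimethylsilyl)methyl]magnesium chloride; 2 3-methoxy-4-(triisopropylsilyloxy)benzaldehyde
Product: 12 (3E,4R,5R)-4-[(isopropoxydimethylsilyl)methyl]-3-[3-methoxy-4-(triisopropylsilyloxy)benzylidene]-5-[3-methoxy-4-(triisopropylsilyloxy)phenyl]dihydrofuran-2(3H)-one, via magnesium lactone enolate 9 (not isolated), via magnesium aldolate 10 (not isolated), via aldol acetate 11 (not isolated)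
Conditions: 8 (2.2 equiv), CuI (1.1 equiv), THF, −30 → −78 °C; 6 added slowly, −78 °C; 2, −78 → −40 °C; Ac2O, DMAP (cat.), → 0 °C; DBU, 0 °C → rt
Reagents that add atoms: none
Why: The homocuprate from 8 and CuI transfers one silylmethyl group to C8, the β-carbon of butenolide 6 (π-complexation, oxidative addition, reductive elimination), to give magnesium enolate 9, which attacks aldehyde 2 through C8' (aldol) to give aldolate 10; Ac2O converts 10 into acetate 11, and DBU removes the C8'–H and expels acetate (E1cB) to give the conjugated benzylidene lactone 12. The closest known reaction type is the tandem cuprate conjugate addition–aldol condensation of 5-substituted butenolides, together with the copper-mediated 1,4-addition of (alkoxysilyl)methyl Grignard reagents to enones. No ring is closed, because the butenolide already holds C7–O–C9'; the step only forms C8–C9 and C8'=C7'. The one lasting stereocentre, C8, is controlled by the adjacent C7 aryl group, which shields one face of the flat butenolide so that the cuprate enters anti and gives the 7,8-trans (4R,5R) lactone; the C8' and C7' centres of 10 and 11 are transient and are erased by the elimination. The E geometry is expected because the elimination and the product both prefer the aryl group anti to the lactone carbonyl. The step needs 1,4-addition to outrun deprotonation of the acidic C7–H, which would racemise 6 through its 2-oxyfuran anion, and this is secured by the low basicity of the stoichiometric cuprate at −78 °C with no free Grignard reagent left, which also reserves aldehyde 2 for the enolate.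

**Step 6**
Reactants: 12 the (3E,4R,5R)-benzylidene lactone
Product: 13 (3E,4R,5R)-4-[(isopropoxydimethylsilyl)methyl]-3-[3-methoxy-4-(triisopropylsilyloxy)benzylidene]-5-[3-methoxy-4-(triisopropylsilyloxy)phenyl]tetrahydrofuran-2-ol (both anomers)
Conditions: DIBAL-H (1.1 equiv), CH2Cl2, −78 °C; Rochelle salt work-up
Reagents that add atoms: none
Why: Partial reduction of a lactone to a lactol with DIBAL-H stops at the aluminium hemiacetal at −78 °C and goes by 1,2-addition on conjugated lactones; the anomeric centre is of no consequence because it becomes CH2 in step 7.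

**Step 7**
Reactants: 13 the benzylidene lactol
Product: 14 (2R,3R,4E)-3-[(isopropoxydimethylsilyl)methyl]-4-[3-methoxy-4-(triisopropylsilyloxy)benzylidene]-2-[3-methoxy-4-(triisopropylsilyloxy)phenyl]tetrahydrofuran
Conditions: Et3SiH (3 equiv), then BF3·OEt2 (promoter), CH2Cl2, −78 °C; cold NaHCO3 quench
Reagents that add atoms: none
Why: Reductive deoxygenation of a lactol (ionic hydrogenation type): BF3 ionises the anomeric C–O bond to the cyclic oxocarbenium ion and Et3SiH delivers hydride to C9', which keeps the styrene conjugation; at −78 °C this ionisation should be much faster than that of the benzylic C7–O bond, and a C7 that opened and reclosed would return to the favoured 7,8-trans arrangement dictated by C8.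

**Step 8**
Reactants: 14 the 4-benzylidene tetrahydrofuran
Product: 15 (2R,3R,4S)-3-[(isopropoxydimethylsilyl)methyl]-4-[3-methoxy-4-(triisopropylsilyloxy)benzyl]-2-[3-methoxy-4-(triisopropylsilyloxy)phenyl]tetrahydrofuran
Conditions: H2 (1 atm), 5% Pd/C, pyridine (cat.), EtOAc, rt
Reagents that add atoms: none
Why: Heterogeneous catalytic hydrogenation should deliver hydrogen to the face of C8'=C7' opposite the adjacent C8 silylmethyl arm, which allylic strain with the cis aryl group pushes pseudoaxial, so C8' is set with the benzyl group cis to the C8 arm (8'S of the target); pyridine is added to suppress hydrogenolysis of the benzylic C7–O bond.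

**Step 9**
Reactants: 15 the (2R,3R,4S)-silylmethyl tetrahydrofuran
Product: 16 [(2R,3S,4S)-4-[3-methoxy-4-(triisopropylsilyloxy)benzyl]-2-[3-methoxy-4-(triisopropylsilyloxy)phenyl]tetrahydrofuran-3-yl]methanol
Conditions: 30% H2O2, KHCO3, THF/MeOH (1:1), 45 °C
Reagents that add atoms: hydrogen peroxide, OO
Why: Tamao oxidation: hydroperoxide adds to the alkoxysilane and C9 migrates from silicon to oxygen, which unmasks the primary alcohol without touching C8; fluoride is left out so that the aryl TIPS ethers are not attacked.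

**Step 10**
Reactants: 17 4-hydroxybenzoic acid
Product: 19 4-(triisopropylsilyloxy)benzoic acid, via silyl ester 18 (not isolated)
Conditions: TIPSCl (2.2 equiv), imidazole, DMF, rt; then K2CO3, THF/MeOH/H2O, rt; 1 M HCl to pH 3–4
Reagents that add atoms: chlorotriisopropylsilane, CC(C)[Si](Cl)(C(C)C)C(C)C
Why: Exhaustive silylation followed by selective hydrolysis of the silyl ester, which is far more labile than the hindered aryl silyl ether, gives the phenol-protected acid.

**Step 11**
Reactants: 16 the (2R,3S,4S)-alcohol; 19 4-(triisopropylsilyloxy)benzoic acid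
Product: 20 [(2R,3S,4S)-4-[3-methoxy-4-(triisopropylsilyloxy)benzyl]-2-[3-methoxy-4-(triisopropylsilyloxy)phenyl]tetrahydrofuran-3-yl]methyl 4-(triisopropylsilyloxy)benzoate
Conditions: EDC·HCl, DMAP, CH2Cl2, 0 °C → rt
Reagents that add atoms: none
Why: Carbodiimide/DMAP esterification (Steglich esterification) of an unhindered primary alcohol, with no phenol free to compete and no stereocentre involved.

**Step 12**
Reactants: 20 the tris-TIPS ester
Product: 21 agastinol, [(2R,3S,4S)-4-(4-hydroxy-3-methoxybenzyl)-2-(4-hydroxy-3-methoxyphenyl)tetrahydrofuran-3-yl]methyl 4-hydroxybenzoate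
Conditions: TBAF (3.3 equiv), AcOH, THF, 0 °C → rt
Reagents that add atoms: none
Why: Fluoride-induced desilylation of the three aryl silyl ethers, buffered with acetic acid so that the phenoxides do not attack the benzoate ester or open the p-hydroxybenzylic C7–O bond through a quinone methide.

**Compound list**
1 | vanillin (4-hydroxy-3-methoxybenzaldehyde) | COc1cc(C=O)ccc1O | starting material
2 | 3-methoxy-4-(triisopropylsilyloxy)benzaldehyde | COc1cc(C=O)ccc1O[Si](C(C)C)(C(C)C)C(C)C | intermediate
3 | methyl propiolate | C#CC(=O)OC | starting material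
4 | methyl (S)-4-hydroxy-4-[3-methoxy-4-(triisopropylsilyloxy)phenyl]but-2-ynoate | COC(=O)C#C[C@@H](O)c1ccc(O[Si](C(C)C)(C(C)C)C(C)C)c(OC)c1 | intermediate
5 | methyl (2Z,4R)-4-hydroxy-4-[3-methoxy-4-(triisopropylsilyloxy)phenyl]but-2-enoate (formed in the flask) | COC(=O)/C=C\[C@@H](O)c1ccc(O[Si](C(C)C)(C(C)C)C(C)C)c(OC)c1 | intermediate
6 | (R)-5-[3-methoxy-4-(triisopropylsilyloxy)phenyl]furan-2(5H)-one | O=C1C=C[C@H](c2ccc(O[Si](C(C)C)(C(C)C)C(C)C)c(OC)c2)O1 | intermediate
7 | (chloromethyl)(isopropoxy)dimethylsilane | CC(C)O[Si](C)(C)CCl | starting material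
8 | [(isopropoxydimethylsilyl)methyl]magnesium chloride | CC(C)O[Si](C)(C)C[Mg]Cl | intermediate
9 | chloromagnesium enolate of (4R,5R)-4-[(isopropoxydimethylsilyl)methyl]-5-[3-methoxy-4-(triisopropylsilyloxy)phenyl]dihydrofuran-2(3H)-one (formed in the flask) | Cl[Mg]OC1=C[C@@H](C[Si](C)(C)OC(C)C)[C@H](c2ccc(O[Si](C(C)C)(C(C)C)C(C)C)c(OC)c2)O1 | intermediate
10 | chloromagnesium alkoxide of (3S,4R,5R)-3-{hydroxy[3-methoxy-4-(triisopropylsilyloxy)phenyl]methyl}-4-[(isopropoxydimethylsilyl)methyl]-5-[3-methoxy-4-(triisopropylsilyloxy)phenyl]dihydrofuran-2(3H)-one, both carbinol epimers (formed in the flask) | O=C1O[C@@H](c2ccc(O[Si](C(C)C)(C(C)C)C(C)C)c(OC)c2)[C@H](C[Si](C)(C)OC(C)C)[C@H]1C(O[Mg]Cl)c1ccc(O[Si](C(C)C)(C(C)C)C(C)C)c(OC)c1 | intermediate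
11 | acetate of the aldol in 10, both carbinol epimers (formed in the flask) | O=C1O[C@@H](c2ccc(O[Si](C(C)C)(C(C)C)C(C)C)c(OC)c2)[C@H](C[Si](C)(C)OC(C)C)[C@H]1C(OC(C)=O)c1ccc(O[Si](C(C)C)(C(C)C)C(C)C)c(OC)c1 | intermediate
12 | (3E,4R,5R)-4-[(isopropoxydimethylsilyl)methyl]-3-[3-methoxy-4-(triisopropylsilyloxy)benzylidene]-5-[3-methoxy-4-(triisopropylsilyloxy)phenyl]dihydrofuran-2(3H)-one | O=C1O[C@@H](c2ccc(O[Si](C(C)C)(C(C)C)C(C)C)c(OC)c2)[C@H](C[Si](C)(C)OC(C)C)/C1=C\c1ccc(O[Si](C(C)C)(C(C)C)C(C)C)c(OC)c1 | intermediate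
13 | (3E,4R,5R)-4-[(isopropoxydimethylsilyl)methyl]-3-[3-methoxy-4-(triisopropylsilyloxy)benzylidene]-5-[3-methoxy-4-(triisopropylsilyloxy)phenyl]tetrahydrofuran-2-ol, both anomers | OC1O[C@@H](c2ccc(O[Si](C(C)C)(C(C)C)C(C)C)c(OC)c2)[C@H](C[Si](C)(C)OC(C)C)/C1=C\c1ccc(O[Si](C(C)C)(C(C)C)C(C)C)c(OC)c1 | intermediate
14 | (2R,3R,4E)-3-[(isopropoxydimethylsilyl)methyl]-4-[3-methoxy-4-(triisopropylsilyloxy)benzylidene]-2-[3-methoxy-4-(triisopropylsilyloxy)phenyl]tetrahydrofuran | C1O[C@@H](c2ccc(O[Si](C(C)C)(C(C)C)C(C)C)c(OC)c2)[C@H](C[Si](C)(C)OC(C)C)/C1=C\c1ccc(O[Si](C(C)C)(C(C)C)C(C)C)c(OC)c1 | intermediate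
15 | (2R,3R,4S)-3-[(isopropoxydimethylsilyl)methyl]-4-[3-methoxy-4-(triisopropylsilyloxy)benzyl]-2-[3-methoxy-4-(triisopropylsilyloxy)phenyl]tetrahydrofuran | C1O[C@@H](c2ccc(O[Si](C(C)C)(C(C)C)C(C)C)c(OC)c2)[C@H](C[Si](C)(C)OC(C)C)[C@@H]1Cc1ccc(O[Si](C(C)C)(C(C)C)C(C)C)c(OC)c1 | intermediate
16 | [(2R,3S,4S)-4-[3-methoxy-4-(triisopropylsilyloxy)benzyl]-2-[3-methoxy-4-(triisopropylsilyloxy)phenyl]tetrahydrofuran-3-yl]methanol | C1O[C@@H](c2ccc(O[Si](C(C)C)(C(C)C)C(C)C)c(OC)c2)[C@H](CO)[C@@H]1Cc1ccc(O[Si](C(C)C)(C(C)C)C(C)C)c(OC)c1 | intermediate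
17 | 4-hydroxybenzoic acid | OC(=O)c1ccc(O)cc1 | starting material
18 | triisopropylsilyl 4-(triisopropylsilyloxy)benzoate (formed in the flask) | CC(C)[Si](C(C)C)(C(C)C)OC(=O)c1ccc(O[Si](C(C)C)(C(C)C)C(C)C)cc1 | intermediate
19 | 4-(triisopropylsilyloxy)benzoic acid | OC(=O)c1ccc(O[Si](C(C)C)(C(C)C)C(C)C)cc1 | intermediate
20 | [(2R,3S,4S)-4-[3-methoxy-4-(triisopropylsilyloxy)benzyl]-2-[3-methoxy-4-(triisopropylsilyloxy)phenyl]tetrahydrofuran-3-yl]methyl 4-(triisopropylsilyloxy)benzoate | C1O[C@@H](c2ccc(O[Si](C(C)C)(C(C)C)C(C)C)c(OC)c2)[C@H](COC(=O)c2ccc(O[Si](C(C)C)(C(C)C)C(C)C)cc2)[C@@H]1Cc1ccc(O[Si](C(C)C)(C(C)C)C(C)C)c(OC)c1 | intermediate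
21 | agastinol | COc1cc(C[C@@H]2CO[C@@H](c3ccc(O)c(OC)c3)[C@@H]2COC(=O)c2ccc(O)cc2)ccc1O | target

**Step count**
Total: 12 steps. Longest linear sequence: 10 steps (1, 2, 3, 5, 6, 7, 8, 9, 11, 12, from vanillin).

**Steps most likely to fail**

Step 5. The cuprate may act as a base on the acidic C7–H, which would racemise 6 through its 2-oxyfuran anion, or it may transfer the silylmethyl group too slowly; the acetylation and elimination may also stay incomplete in the same flask. The fallback sets out from 6 and comes back at 12, and it separates the three events. The 1,4-addition is run under copper catalysis with a chlorosilane that silylates the enolate as it forms (8, CuI cat., TMSCl, THF, −78 °C), which should speed the addition relative to deprotonation. It gives the trimethylsilyl ketene acetal F1, which dilute acid hydrolyses on work-up to the saturated trans-lactone F2. LiHMDS (THF, −78 °C) then forms the enolate of F2, which has no acidic C7–H left, and aldehyde 2 gives the aldol F3. MsCl/Et3N converts it into the mesylate F4, and DBU eliminates this to 12.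

Step 7. Hydride may be delivered to the benzylic terminus C7' of the allyl-type oxocarbenium ion instead of C9', which would end in an uncontrolled C8' centre. The C7–O bond may also ionise, or the Si–O-isopropyl group may exchange with BF3. The fallback sets out from 12 and comes back at 15, and it saturates the alkene before any cation is made. Hydrogenation of 12 (H2, Rh/Al2O3, EtOAc) anti to the C8 arm should give the cis-lactone F5. DIBAL-H at −78 °C gives the saturated lactol F6, and Et3SiH/BF3·OEt2 at −78 °C reduces its ordinary, non-allylic oxocarbenium ion to 15, so that step 8 is no longer needed.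

Step 9. The aryl TIPS ethers may be partly lost in warm alkaline peroxide, and the free phenols would then compete in the acylation of step 11. The fallback sets out from 15 and comes back at 21, and it gives up phenol protection altogether. Tamao oxidation with fluoride (KF, KHCO3, H2O2, THF/MeOH) followed by TBAF removes the silicon at C9 and both aryl TIPS groups and gives the (2R,3S,4S)-triol F7. A Mitsunobu esterification of F7 with unprotected 4-hydroxybenzoic acid 17 (PPh3, DIAD, THF, 0 °C) should then acylate only the primary C9 alcohol, because only the carboxylic acid is acidic enough to serve as the pronucleophile. This gives 21 directly and replaces steps 10 to 12.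

**Further compounds**
F1 | step 5 | {[(4R,5R)-4-[(isopropoxydimethylsilyl)methyl]-5-[3-methoxy-4-(triisopropylsilyloxy)phenyl]-4,5-dihydrofuran-2-yl]oxy}trimethylsilane | C[Si](C)(C)OC1=C[C@@H](C[Si](C)(C)OC(C)C)[C@H](c2ccc(O[Si](C(C)C)(C(C)C)C(C)C)c(OC)c2)O1
F2 | step 5 | (4R,5R)-4-[(isopropoxydimethylsilyl)methyl]-5-[3-methoxy-4-(triisopropylsilyloxy)phenyl]dihydrofuran-2(3H)-one | O=C1C[C@@H](C[Si](C)(C)OC(C)C)[C@H](c2ccc(O[Si](C(C)C)(C(C)C)C(C)C)c(OC)c2)O1
F3 | step 5 | (3S,4R,5R)-3-{hydroxy[3-methoxy-4-(triisopropylsilyloxy)phenyl]methyl}-4-[(isopropoxydimethylsilyl)methyl]-5-[3-methoxy-4-(triisopropylsilyloxy)phenyl]dihydrofuran-2(3H)-one, both carbinol epimers | O=C1O[C@@H](c2ccc(O[Si](C(C)C)(C(C)C)C(C)C)c(OC)c2)[C@H](C[Si](C)(C)OC(C)C)[C@H]1C(O)c1ccc(O[Si](C(C)C)(C(C)C)C(C)C)c(OC)c1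
F4 | step 5 | methanesulfonate of F3, both epimers | O=C1O[C@@H](c2ccc(O[Si](C(C)C)(C(C)C)C(C)C)c(OC)c2)[C@H](C[Si](C)(C)OC(C)C)[C@H]1C(OS(C)(=O)=O)c1ccc(O[Si](C(C)C)(C(C)C)C(C)C)c(OC)c1
F5 | step 7 | (3S,4R,5R)-4-[(isopropoxydimethylsilyl)methyl]-3-[3-methoxy-4-(triisopropylsilyloxy)benzyl]-5-[3-methoxy-4-(triisopropylsilyloxy)phenyl]dihydrofuran-2(3H)-one | O=C1O[C@@H](c2ccc(O[Si](C(C)C)(C(C)C)C(C)C)c(OC)c2)[C@H](C[Si](C)(C)OC(C)C)[C@@H]1Cc1ccc(O[Si](C(C)C)(C(C)C)C(C)C)c(OC)c1
F6 | step 7 | (3S,4R,5R)-4-[(isopropoxydimethylsilyl)methyl]-3-[3-methoxy-4-(triisopropylsilyloxy)benzyl]-5-[3-methoxy-4-(triisopropylsilyloxy)phenyl]tetrahydrofuran-2-ol, both anomers | OC1O[C@@H](c2ccc(O[Si](C(C)C)(C(C)C)C(C)C)c(OC)c2)[C@H](C[Si](C)(C)OC(C)C)[C@@H]1Cc1ccc(O[Si](C(C)C)(C(C)C)C(C)C)c(OC)c1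
F7 | step 9 | 4-[(2R,3S,4S)-4-(4-hydroxy-3-methoxybenzyl)-3-(hydroxymethyl)tetrahydrofuran-2-yl]-2-methoxyphenol | C1O[C@@H](c2ccc(O)c(OC)c2)[C@H](CO)[C@@H]1Cc1ccc(O)c(OC)c1
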